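The readings stem from a simulated flask with constants of no real substance, and the scatter is random.

Start from a ratio: the share of substrate the chain can turn in the time given, over the share of target the partner charge can pay for. Call it the reach ratio.

| flask | substrate | partner | initiator | radical scavenger | remark | time |
|---|---|---|---|---|---|---|
| theta | 0.80 M | 0.30 equiv | 5 mol% | 0.091 mol% | run made earlier |  |
| zeta | 0.80 M | 0.64 equiv | 5 mol% | 0.091 mol% | run made earlier |  |
| gamma | 0.80 M | 0.91 equiv | 5 mol% | 0.091 mol% | run made earlier |  |
| epsilon | 0.80 M | 1.2 equiv | 2.5 mol% | 0.091 mol% | run made earlier |  |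
| north | 0.80 M | 1.20 equiv | 5 mol% | 0.091 mol% |  | 2.0 h |
| north-west | 1.5 M | 0.400 equiv | 1.5 mol% | 0.091 mol% |  | 2.0 h |

| run | time / min | target / % | substrate / % |
|---|---|---|---|
| theta | 12.0 | 2.6 | 97.6 |
| theta | 25.0 | 15.9 | 85.3 |
| theta | 40.0 | 26.1 | 72.8 |
| theta | 50.0 | 28.5 | 70.5 |
| theta | 60.0 | 31.3 | 70.1 |
| zeta | 5.00 | 0 | 100.9 |
| zeta | 15.0 | 6.1 | 92.5 |
| zeta | 30.0 | 17.8 | 80.7 |
| zeta | 40.0 | 25.2 | 74.5 |
| zeta | 60.0 | 38.6 | 60.3 |
| gamma | 12.0 | 0.9 | 97.0 |
| gamma | 25.0 | 15.6 | 83.6 |
| gamma | 40.0 | 26.9 | 72.7 |
| gamma | 50.0 | 32.2 | 66.2 |
| gamma | 60.0 | 39.7 | 61.0 |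
| epsilon | 5.00 | 1.2 | 99.1 |
| epsilon | 15.0 | 0 | 100.1 |
| epsilon | 30.0 | 8.2 | 91.4 |
| epsilon | 40.0 | 15.1 | 87.3 |
| epsilon | 60.0 | 25.1 | 75.7 |

(each reading ± 1 percentage point)

- a species is counted by the substrate in it: one ended chains A counts as two
- on the list of suspects stand: chain carrier + radical scavenger -> ended chains C; 2 chain carrier -> ended chains A; partner + chain carrier -> target + initiating radical; substrate + initiating radical <-> chain carrier; 2 initiating radical -> ended chains B; initiator -> 2 initiating radical
- where the amount of substrate changes, what is given in equivalents or mol% on it follows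
- no earlier run changes the charge of radical scavenger; that part of a forecast is a guess

- the flask that ends with the higher amount of target, in percent of the substrate charged, or "neither" when 2 percentage points or less lies between them (north / north-west / neither)
- final target, as a percentage of the substrate charged, in north
- final target, as a percentage of the substrate charged, in north-west

Read the ceiling first. Each target takes one partner, so theta should stop at 30.0%, and its last reading is 31.3%. Partner is the limiting reagent there.

Now read the reach. Below the ceiling, zeta and gamma differ in partner charge, yet at 60.0 min zeta has 38.6% and gamma 39.7%. So treat substrate loss as pseudo-first-order. Zeta gives a reading of 0.00951 min⁻¹ for the constant.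

But the curve starts late. Extrapolate zeta back to the full charge and the delay is 6.80 min. Take it as the time the radicals from initiator need to use up the radical scavenger.

Test this on epsilon, with its initiator cut. Its constant is 0.00628 min⁻¹, a reading ratio of 1.51. That stands nearer 1.41 than 2, so scale the constant by the square root of initiator concentration. Its delay is 15.7 min, so scale delay by scavenger over initiator.

North then reaches 65.9%, a ratio of 0.549. North-west has 0.00713 min⁻¹ and a delay of 22.7 min. It reaches 50.0%, so its reach ratio is 1.25.

Object: initiator decays, and no earlier run goes past 60.0 min. If each radical scavenger takes one radical and each initiator gives two, the delay implies an initiator decay constant of 0.00134 min⁻¹. Replace the decaying square root by its mean, a factor of 0.961. North-west's ratio is still 1.22. So commit: north follows its reach, and north-west stops at its ceiling of 40.0%.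

The forecast says north, with 64% and 39.5%: “Uncapped this gives about 47%, so partner caps it near 40%”. My reach differs a little from its figures, at 65.9% for north and 50.0% for north-west.

    chain carrier + radical scavenger → ended chains C (k = 2.69 × 10⁸ M⁻¹ s⁻¹)
    2 chain carrier → ended chains A (k = 1.00 × 10⁶ M⁻¹ s⁻¹)
    partner + chain carrier → target + initiating radical (k = 3.78 × 10⁵ M⁻¹ min⁻¹)
    substrate + initiating radical ⇌ chain carrier (K = 1.24 × 10⁶ M⁻¹, k = 3.05 × 10⁵ M⁻¹ min⁻¹)
    2 initiating radical → ended chains B (k = 6.00 × 10⁸ M⁻¹ s⁻¹)
    initiator → 2 initiating radical (k = 0.00101 min⁻¹)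

The flask gives north, with 66.6% in north and 40.0% in north-west. North ends with 45% of its partner left, at a ratio of 0.549. North-west ends with 0.041% of its partner and 60% of its substrate left, at a ratio of 1.25. At the asked time in north-west, the half-life of partner by its step with chain carrier is 0.053 h, far shorter than the 2.0 h of the run. The neighbour of north-west with 0.160 equiv of partner has a ratio of 3.12 and ends at 16.0% of target, with 0% of its partner left.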